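## Retrosynthetic overview

1. The target comes from its allyl ester/silyl ether form; the last operations are C8 O-acylation, desilylation and a neutral deallylation, so the hydroxy acid never sees acid or base.
2. Key step: the only ring is closed late by an intramolecular Nozaki–Hiyama–Kishi-type 2-(alkoxycarbonyl)allylation (C7–C8 bond) of an acyclic aldehyde/allylic bromide, which makes the carbocycle, C7, C8 and the α-methylene ester at once.
3. The geometry-defined allylic bromide comes from hydroalumination/hydroxymethylation of an ynoate, itself made by Felkin–Anh addition of lithiated allyl propiolate to the C6 aldehyde (sets C6).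
4. C5 (tertiary) and C10 (quaternary) come from one enantioselective boron-mediated Ireland–Claisen rearrangement of an achiral (E)-allylic ester.
5. Building blocks: but-3-yn-1-ol, 4-methyl hydrogen itaconate, propiolic acid, ethyl 2-(hydroxymethyl)acrylate. Ring order: one ring only, formed in step 16.

Assumption: the (4R,5R) boron controller is taken to give the (2R,3S) Claisen acid; this sense is assigned by analogy with geranyl-type esters, and the mirror-image controller would give the antipode.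

Locants C1–C15 in the text are elemane locants: ring C5–C10; C1=C2 vinyl and C14 methyl on C10; C3/C4/C15 the oxygenated isopropenyl unit on C5; C11(=C13)–C12 the acrylate unit on C7.

## Route

Step 1
Reactants: 1 but-3-yn-1-ol
Product: 2 1-[(but-3-yn-1-yloxy)methyl]-4-methoxybenzene
Conditions: NaH, 4-methoxybenzyl chloride, Bu4NI (cat.), THF–DMF, 0 °C to rt
Reagents that add atoms: 4-methoxybenzyl chloride, COc1ccc(CCl)cc1
Why: Williamson etherification of the sodium alkoxide; the terminal alkyne is not touched by NaH under these conditions.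

Step 2
Reactants: 2 1-[(but-3-yn-1-yloxy)methyl]-4-methoxybenzene
Product: 4 (2E)-5-[(4-methoxybenzyl)oxy]-3-methylpent-2-en-1-ol, via alkenyldimethylalane 3 (not isolated)
Conditions: Me3Al (2.5 equiv), (C5H5)2ZrCl2 (0.25 equiv), CH2Cl2, 0 °C to rt; then (CH2O)n, THF, 0 °C to rt; aq. potassium sodium tartrate work-up
Reagents that add atoms: trimethylaluminium, C[Al](C)C; formaldehyde (from paraformaldehyde), C=O
Why: Zirconium-catalysed Negishi carboalumination adds Me–Al syn across the terminal alkyne (methyl to the internal carbon) and the alkenylalane is hydroxymethylated with retention, which fixes the (E)-trisubstituted alkene.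

Step 3
Reactants: 5 4-methoxy-2-methylidene-4-oxobutanoic acid (4-methyl hydrogen itaconate)
Product: 7 methyl 3-(hydroxymethyl)but-3-enoate, via mixed carbonic anhydride 6 (not isolated)
Conditions: ClCO2Et, Et3N, THF, −10 °C; then NaBH4, THF–H2O, 0 °C
Reagents that add atoms: none
Why: Mixed-anhydride activation lets NaBH4 reduce only the carboxylic acid (1,2-reduction to the allylic alcohol) beside the methyl ester.

Step 4
Reactants: 7 methyl 3-(hydroxymethyl)but-3-enoate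
Product: 8 methyl 3-{[(tert-butyldimethylsilyl)oxy]methyl}but-3-enoate
Conditions: tBuMe2SiCl, imidazole, CH2Cl2, 0 °C to rt
Reagents that add atoms: tert-butyldimethylsilyl chloride, CC(C)(C)[Si](C)(C)Cl
Why: Standard silylation of a primary allylic alcohol, done at once so that the hydroxy ester cannot lactonise.

Step 5
Reactants: 8 methyl 3-{[(tert-butyldimethylsilyl)oxy]methyl}but-3-enoate
Product: 9 3-{[(tert-butyldimethylsilyl)oxy]methyl}but-3-enoic acid
Conditions: LiOH, THF–H2O, 0 °C; then 1 M HCl to pH 4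
Reagents that add atoms: lithium hydroxide, [Li+].[OH-]
Why: Saponification at 0 °C is mild enough to keep the β,γ-alkene out of conjugation and the silyl ether intact.

Step 6
Reactants: 4 (2E)-5-[(4-methoxybenzyl)oxy]-3-methylpent-2-en-1-ol; 9 3-{[(tert-butyldimethylsilyl)oxy]methyl}but-3-enoic acid
Product: 10 (2E)-5-[(4-methoxybenzyl)oxy]-3-methylpent-2-en-1-yl 3-{[(tert-butyldimethylsilyl)oxy]methyl}but-3-enoate
Conditions: N,N'-dicyclohexylcarbodiimide, 4-(dimethylamino)pyridine (5 mol %), CH2Cl2, −20 to 0 °C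
Reagents that add atoms: none
Why: Steglich esterification; low temperature and little base keep the β,γ-unsaturated acid from isomerising.

Step 7
Reactants: 10 (2E)-5-[(4-methoxybenzyl)oxy]-3-methylpent-2-en-1-yl 3-{[(tert-butyldimethylsilyl)oxy]methyl}but-3-enoate
Product: 13 (2R,3S)-2-{3-[(tert-butyldimethylsilyl)oxy]prop-1-en-2-yl}-3-{2-[(4-methoxybenzyl)oxy]ethyl}-3-methylpent-4-enoic acid, via boron ketene acetal 11 (not isolated), via acyloxyborane 12 (not isolated)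
Conditions: (4R,5R)-2-bromo-1,3-bis{[3,5-bis(trifluoromethyl)phenyl]sulfonyl}-4,5-diphenyl-1,3,2-diazaborolidine (1.2 equiv), Et3N, toluene–hexane, −78 °C, then −20 to 4 °C; aq. work-up
Reagents that add atoms: none
Why: Enantioselective boron-mediated Ireland–Claisen rearrangement: soft enolisation gives the O-boryl ketene acetal with C4 trans to O–B, which rearranges through a chair with C9 equatorial and the methyl axial on the (E)-alkene, so C5 and C10 form with the elemane relative configuration while the C2-symmetric ligand on boron shields one enolate face and sets the absolute configuration.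

Step 8
Reactants: 13 (2R,3S)-2-{3-[(tert-butyldimethylsilyl)oxy]prop-1-en-2-yl}-3-{2-[(4-methoxybenzyl)oxy]ethyl}-3-methylpent-4-enoic acid
Product: 14 (2R,3S)-2-{3-[(tert-butyldimethylsilyl)oxy]prop-1-en-2-yl}-3-{2-[(4-methoxybenzyl)oxy]ethyl}-3-methylpent-4-en-1-ol
Conditions: LiAlH4, Et2O, 0 °C to rt
Reagents that add atoms: none
Why: Hydride reduction of the acid; ethers, silyl ethers and isolated alkenes are inert and no stereocentre is touched.

Step 9
Reactants: 14 (2R,3S)-2-{3-[(tert-butyldimethylsilyl)oxy]prop-1-en-2-yl}-3-{2-[(4-methoxybenzyl)oxy]ethyl}-3-methylpent-4-en-1-ol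
Product: 15 (2R,3S)-2-{3-[(tert-butyldimethylsilyl)oxy]prop-1-en-2-yl}-3-{2-[(4-methoxybenzyl)oxy]ethyl}-3-methylpent-4-enal
Conditions: Dess–Martin periodinane, NaHCO3, CH2Cl2, 0 °C; used at once
Reagents that add atoms: none
Why: Buffered Dess–Martin oxidation is non-basic, so the β,γ-unsaturated aldehyde is neither epimerised at C5 nor conjugated.

Step 10
Reactants: 16 prop-2-ynoic acid (propiolic acid)
Product: 17 prop-2-en-1-yl prop-2-ynoate (allyl propiolate)
Conditions: prop-2-en-1-ol (3 equiv), 4-methylbenzenesulfonic acid monohydrate (5 mol %), benzene, reflux (Dean–Stark)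
Reagents that add atoms: prop-2-en-1-ol, C=CCO
Why: Fischer esterification driven by water removal; the allyl ester is chosen because it can be removed at the end under neutral conditions.

Step 11
Reactants: 15 (2R,3S)-2-{3-[(tert-butyldimethylsilyl)oxy]prop-1-en-2-yl}-3-{2-[(4-methoxybenzyl)oxy]ethyl}-3-methylpent-4-enal; 17 prop-2-en-1-yl prop-2-ynoate
Product: 20 prop-2-en-1-yl (4R,5R,6S)-5-{3-[(tert-butyldimethylsilyl)oxy]prop-1-en-2-yl}-6-{2-[(4-methoxybenzyl)oxy]ethyl}-6-methyl-4-[(triethylsilyl)oxy]oct-7-en-2-ynoate, via lithium acetylide 18 (not isolated), via lithium alkoxide 19 (not isolated)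
Conditions: 17 (1.4 equiv), LiN(SiMe3)2 (1.3 equiv), THF, −78 °C; then 15, −78 °C; then Et3SiOTf (2.2 equiv), −78 to −40 °C
Reagents that add atoms: triethylsilyl trifluoromethanesulfonate, CC[Si](CC)(CC)OS(=O)(=O)C(F)(F)F
Why: Felkin–Anh 1,2-addition of a lithium acetylide: with the quaternary C10 anti to the nucleophile and H5 on the side of attack the (4R) carbinol (C6, trans to the C5 substituent in the later ring) is favoured, and the alkoxide is silylated in the same flask; the acetylide is made with a deficit of base so the epimerisable aldehyde never meets free amide.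

Step 12
Reactants: 20 prop-2-en-1-yl (4R,5R,6S)-5-{3-[(tert-butyldimethylsilyl)oxy]prop-1-en-2-yl}-6-{2-[(4-methoxybenzyl)oxy]ethyl}-6-methyl-4-[(triethylsilyl)oxy]oct-7-en-2-ynoate
Product: 22 prop-2-en-1-yl (2Z,4S,5R,6S)-5-{3-[(tert-butyldimethylsilyl)oxy]prop-1-en-2-yl}-2-(hydroxymethyl)-6-{2-[(4-methoxybenzyl)oxy]ethyl}-6-methyl-4-[(triethylsilyl)oxy]octa-2,7-dienoate, via alumino enoate 21 (not isolated)
Conditions: iBu2AlH, (Me2N)3PO, THF, 0 °C; then CH2O (monomeric, in THF), −20 °C to rt; aq. potassium sodium tartrate work-up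
Reagents that add atoms: formaldehyde, C=O
Why: Vinylalumination: the phosphoramide-complexed hydride adds 1,4 to the ynoate with H and Al syn, and the α-alumino enoate (or its allenolate, attacked on the side of H7) is hydroxymethylated at C11, so CH2OH ends up cis to H7 and C6 cis to the ester, the kinetic (Z) geometry needed for the ring closure.

Step 13
Reactants: 22 prop-2-en-1-yl (2Z,4S,5R,6S)-5-{3-[(tert-butyldimethylsilyl)oxy]prop-1-en-2-yl}-2-(hydroxymethyl)-6-{2-[(4-methoxybenzyl)oxy]ethyl}-6-methyl-4-[(triethylsilyl)oxy]octa-2,7-dienoate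
Product: 23 prop-2-en-1-yl (2E,4S,5R,6S)-2-(bromomethyl)-5-{3-[(tert-butyldimethylsilyl)oxy]prop-1-en-2-yl}-6-{2-[(4-methoxybenzyl)oxy]ethyl}-6-methyl-4-[(triethylsilyl)oxy]octa-2,7-dienoate
Conditions: CBr4, PPh3, CH2Cl2, −20 to 0 °C
Reagents that add atoms: carbon tetrabromide, BrC(Br)(Br)Br
Why: Appel bromination by SN2 at the primary allylic carbon under neutral conditions keeps the alkene position and geometry (now named E) and spares the silyl ethers.

Step 14
Reactants: 23 prop-2-en-1-yl (2E,4S,5R,6S)-2-(bromomethyl)-5-{3-[(tert-butyldimethylsilyl)oxy]prop-1-en-2-yl}-6-{2-[(4-methoxybenzyl)oxy]ethyl}-6-methyl-4-[(triethylsilyl)oxy]octa-2,7-dienoate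
Product: 24 prop-2-en-1-yl (2E,4S,5R,6S)-2-(bromomethyl)-5-{3-[(tert-butyldimethylsilyl)oxy]prop-1-en-2-yl}-6-(2-hydroxyethyl)-6-methyl-4-[(triethylsilyl)oxy]octa-2,7-dienoate
Conditions: 2,3-dichloro-5,6-dicyano-1,4-benzoquinone, CH2Cl2–pH 7 buffer, 0 °C
Reagents that add atoms: none
Why: Oxidative cleavage of the 4-methoxybenzyl ether under buffered conditions leaves the silyl ethers, the allylic bromide and the alkenes untouched.

Step 15
Reactants: 24 prop-2-en-1-yl (2E,4S,5R,6S)-2-(bromomethyl)-5-{3-[(tert-butyldimethylsilyl)oxy]prop-1-en-2-yl}-6-(2-hydroxyethyl)-6-methyl-4-[(triethylsilyl)oxy]octa-2,7-dienoate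
Product: 25 prop-2-en-1-yl (2E,4S,5R,6S)-2-(bromomethyl)-5-{3-[(tert-butyldimethylsilyl)oxy]prop-1-en-2-yl}-6-methyl-6-(2-oxoethyl)-4-[(triethylsilyl)oxy]octa-2,7-dienoate
Conditions: Dess–Martin periodinane, NaHCO3, CH2Cl2, 0 °C to rt
Reagents that add atoms: none
Why: Dess–Martin oxidation of the primary alcohol; the aldehyde has no α-stereocentre and the allylic bromide survives.

Step 16
Reactants: 25 prop-2-en-1-yl (2E,4S,5R,6S)-2-(bromomethyl)-5-{3-[(tert-butyldimethylsilyl)oxy]prop-1-en-2-yl}-6-methyl-6-(2-oxoethyl)-4-[(triethylsilyl)oxy]octa-2,7-dienoate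
Product: 27 prop-2-en-1-yl 2-[(1R,2R,3R,4S,6S)-3-{3-[(tert-butyldimethylsilyl)oxy]prop-1-en-2-yl}-4-ethenyl-6-hydroxy-4-methyl-2-[(triethylsilyl)oxy]cyclohexyl]prop-2-enoate, via allylchromium dichloride 26 (not isolated)
Conditions: CrCl2 (6 equiv), THF, 0.005 M (slow addition of 25), 0 °C to rt; aq. NH4Cl at 0 °C
Reagents that add atoms: none
Why: Intramolecular Nozaki–Hiyama–Kishi-type carbonyl allylation: divalent chromium turns the bromide into an allylchromium that adds through C7 to the C8 aldehyde in a closed chair–chair (trans-decalin-like) Zimmerman–Traxler transition state with the C5 and C6 substituents equatorial, H6 eclipsing the ester and C6 trans to CH2Cr, so C7–C11 and C8–OH both form equatorial (all-trans C5–C8 array) and the α-methylene ester appears by allylic transposition.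

Step 17
Reactants: 28 ethyl 2-(hydroxymethyl)prop-2-enoate
Product: 29 ethyl 2-{[(tert-butyldimethylsilyl)oxy]methyl}prop-2-enoate
Conditions: tBuMe2SiCl, imidazole, CH2Cl2, 0 °C to rt
Reagents that add atoms: tert-butyldimethylsilyl chloride, CC(C)(C)[Si](C)(C)Cl
Why: Standard silylation of the primary allylic alcohol.

Step 18
Reactants: 29 ethyl 2-{[(tert-butyldimethylsilyl)oxy]methyl}prop-2-enoate
Product: 30 2-{[(tert-butyldimethylsilyl)oxy]methyl}prop-2-enoic acid
Conditions: LiOH, THF–H2O, 0 °C; then 1 M HCl to pH 4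
Reagents that add atoms: lithium hydroxide, [Li+].[OH-]
Why: Saponification of the ethyl ester; the α-substituted acrylate is a poor Michael acceptor for hydroxide at 0 °C.

Step 19
Reactants: 27 prop-2-en-1-yl 2-[(1R,2R,3R,4S,6S)-3-{3-[(tert-butyldimethylsilyl)oxy]prop-1-en-2-yl}-4-ethenyl-6-hydroxy-4-methyl-2-[(triethylsilyl)oxy]cyclohexyl]prop-2-enoate; 30 2-{[(tert-butyldimethylsilyl)oxy]methyl}prop-2-enoic acid
Product: 31 prop-2-en-1-yl 2-[(1R,2R,3R,4S,6S)-6-{[2-({[tert-butyldimethylsilyl]oxy}methyl)prop-2-enoyl]oxy}-3-{3-[(tert-butyldimethylsilyl)oxy]prop-1-en-2-yl}-4-ethenyl-4-methyl-2-[(triethylsilyl)oxy]cyclohexyl]prop-2-enoate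
Conditions: N,N'-dicyclohexylcarbodiimide, 4-(dimethylamino)pyridine (0.3 equiv), CH2Cl2, 0 °C to rt
Reagents that add atoms: none
Why: Steglich esterification of the only free hydroxyl (equatorial C8–OH); acylation is faster than lactonisation onto the bulky allyl ester and C6–O is still silylated.

Step 20
Reactants: 31 prop-2-en-1-yl 2-[(1R,2R,3R,4S,6S)-6-{[2-({[tert-butyldimethylsilyl]oxy}methyl)prop-2-enoyl]oxy}-3-{3-[(tert-butyldimethylsilyl)oxy]prop-1-en-2-yl}-4-ethenyl-4-methyl-2-[(triethylsilyl)oxy]cyclohexyl]prop-2-enoate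
Product: 32 prop-2-en-1-yl 2-[(1S,2R,3R,4S,6S)-4-ethenyl-2-hydroxy-6-{[2-(hydroxymethyl)prop-2-enoyl]oxy}-3-(3-hydroxyprop-1-en-2-yl)-4-methylcyclohexyl]prop-2-enoate
Conditions: HF·pyridine, pyridine, THF, 0 °C to rt
Reagents that add atoms: none
Why: Buffered fluoride desilylation removes the triethylsilyl and both primary allylic tert-butyldimethylsilyl ethers while both esters stay and the weakly acidic medium does not lactonise the hydroxy ester.

Step 21
Reactants: 32 prop-2-en-1-yl 2-[(1S,2R,3R,4S,6S)-4-ethenyl-2-hydroxy-6-{[2-(hydroxymethyl)prop-2-enoyl]oxy}-3-(3-hydroxyprop-1-en-2-yl)-4-methylcyclohexyl]prop-2-enoate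
Product: 33 2-[(1S,2R,3R,4S,6S)-4-ethenyl-2-hydroxy-6-{[2-(hydroxymethyl)prop-2-enoyl]oxy}-3-(3-hydroxyprop-1-en-2-yl)-4-methylcyclohexyl]prop-2-enoic acid (CNP0509685.1)
Conditions: Pd(PPh3)4 (5 mol %), N-methylaniline (3 equiv), THF, 0 °C to rt; neutral work-up
Reagents that add atoms: none
Why: Tsuji–Trost deallylation: zerovalent palladium ionises only the allyl ester (the C8 ester is not allylic) and the weakly nucleophilic aniline takes the allyl group, freeing the acid under neutral conditions so the 6-hydroxy acid does not close to the lactone.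

## Compound list

1 | but-3-yn-1-ol | C#CCCO | starting material
2 | 1-[(but-3-yn-1-yloxy)methyl]-4-methoxybenzene | C#CCCOCc1ccc(OC)cc1 | intermediate
3 | [(1E)-4-[(4-methoxybenzyl)oxy]-2-methylbut-1-en-1-yl]dimethylalane | C[Al](C)/C=C(\C)CCOCc1ccc(OC)cc1 | intermediate
4 | (2E)-5-[(4-methoxybenzyl)oxy]-3-methylpent-2-en-1-ol | OC/C=C(\C)CCOCc1ccc(OC)cc1 | intermediate
5 | 4-methoxy-2-methylidene-4-oxobutanoic acid (4-methyl hydrogen itaconate) | COC(=O)CC(=C)C(=O)O | starting material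
6 | ethoxycarbonyl 4-methoxy-2-methylidene-4-oxobutanoate (mixed carbonic anhydride) | COC(=O)CC(=C)C(=O)OC(=O)OCC | intermediate
7 | methyl 3-(hydroxymethyl)but-3-enoate | COC(=O)CC(=C)CO | intermediate
8 | methyl 3-{[(tert-butyldimethylsilyl)oxy]methyl}but-3-enoate | COC(=O)CC(=C)CO[Si](C)(C)C(C)(C)C | intermediate
9 | 3-{[(tert-butyldimethylsilyl)oxy]methyl}but-3-enoic acid | OC(=O)CC(=C)CO[Si](C)(C)C(C)(C)C | intermediate
10 | (2E)-5-[(4-methoxybenzyl)oxy]-3-methylpent-2-en-1-yl 3-{[(tert-butyldimethylsilyl)oxy]methyl}but-3-enoate | COc1ccc(COCC/C(C)=C/COC(=O)CC(=C)CO[Si](C)(C)C(C)(C)C)cc1 | intermediate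
11 | (1Z)-O-boryl ketene acetal of 10 (C4 trans to O–B; boron in the (4R,5R)-1,3-bis{[3,5-bis(trifluoromethyl)phenyl]sulfonyl}-4,5-diphenyl-1,3,2-diazaborolidin-2-yl ring) | C=C(CO[Si](C)(C)C(C)(C)C)/C=C(/OB1N(S(=O)(=O)c2cc(C(F)(F)F)cc(C(F)(F)F)c2)[C@H](c2ccccc2)[C@@H](c2ccccc2)N1S(=O)(=O)c1cc(C(F)(F)F)cc(C(F)(F)F)c1)OC/C=C(\C)CCOCc1ccc(OC)cc1 | intermediate
12 | 2-acyloxy-(4R,5R)-diazaborolidine of acid 13 (boron carboxylate formed by the rearrangement) | C=C[C@](C)(CCOCc1ccc(OC)cc1)[C@@H](C(=O)OB1N(S(=O)(=O)c2cc(C(F)(F)F)cc(C(F)(F)F)c2)[C@H](c2ccccc2)[C@@H](c2ccccc2)N1S(=O)(=O)c1cc(C(F)(F)F)cc(C(F)(F)F)c1)C(=C)CO[Si](C)(C)C(C)(C)C | intermediate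
13 | (2R,3S)-2-{3-[(tert-butyldimethylsilyl)oxy]prop-1-en-2-yl}-3-{2-[(4-methoxybenzyl)oxy]ethyl}-3-methylpent-4-enoic acid | C=C[C@](C)(CCOCc1ccc(OC)cc1)[C@@H](C(=O)O)C(=C)CO[Si](C)(C)C(C)(C)C | intermediate
14 | (2R,3S)-2-{3-[(tert-butyldimethylsilyl)oxy]prop-1-en-2-yl}-3-{2-[(4-methoxybenzyl)oxy]ethyl}-3-methylpent-4-en-1-ol | C=C[C@](C)(CCOCc1ccc(OC)cc1)[C@@H](CO)C(=C)CO[Si](C)(C)C(C)(C)C | intermediate
15 | (2R,3S)-2-{3-[(tert-butyldimethylsilyl)oxy]prop-1-en-2-yl}-3-{2-[(4-methoxybenzyl)oxy]ethyl}-3-methylpent-4-enal | C=C[C@](C)(CCOCc1ccc(OC)cc1)[C@@H](C=O)C(=C)CO[Si](C)(C)C(C)(C)C | intermediate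
16 | prop-2-ynoic acid | C#CC(=O)O | starting material
17 | prop-2-en-1-yl prop-2-ynoate | C#CC(=O)OCC=C | intermediate
18 | lithium acetylide of 17 | [Li]C#CC(=O)OCC=C | intermediate
19 | lithium (4R,5R,6S)-alkoxide formed from 15 and 18 | C=C[C@](C)(CCOCc1ccc(OC)cc1)[C@@H]([C@@H](O[Li])C#CC(=O)OCC=C)C(=C)CO[Si](C)(C)C(C)(C)C | intermediate
20 | prop-2-en-1-yl (4R,5R,6S)-5-{3-[(tert-butyldimethylsilyl)oxy]prop-1-en-2-yl}-6-{2-[(4-methoxybenzyl)oxy]ethyl}-6-methyl-4-[(triethylsilyl)oxy]oct-7-en-2-ynoate | C=C[C@](C)(CCOCc1ccc(OC)cc1)[C@@H]([C@@H](O[Si](CC)(CC)CC)C#CC(=O)OCC=C)C(=C)CO[Si](C)(C)C(C)(C)C | intermediate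
21 | prop-2-en-1-yl (2E,4R,5R,6S)-2-(diisobutylalumanyl) analogue of 22 (H7 and Al cis) | C=C[C@](C)(CCOCc1ccc(OC)cc1)[C@@H]([C@@H](O[Si](CC)(CC)CC)/C=C(/[Al](CC(C)C)CC(C)C)C(=O)OCC=C)C(=C)CO[Si](C)(C)C(C)(C)C | intermediate
22 | prop-2-en-1-yl (2Z,4S,5R,6S)-5-{3-[(tert-butyldimethylsilyl)oxy]prop-1-en-2-yl}-2-(hydroxymethyl)-6-{2-[(4-methoxybenzyl)oxy]ethyl}-6-methyl-4-[(triethylsilyl)oxy]octa-2,7-dienoate | C=C[C@](C)(CCOCc1ccc(OC)cc1)[C@@H]([C@@H](O[Si](CC)(CC)CC)/C=C(/CO)C(=O)OCC=C)C(=C)CO[Si](C)(C)C(C)(C)C | intermediate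
23 | prop-2-en-1-yl (2E,4S,5R,6S)-2-(bromomethyl)-5-{3-[(tert-butyldimethylsilyl)oxy]prop-1-en-2-yl}-6-{2-[(4-methoxybenzyl)oxy]ethyl}-6-methyl-4-[(triethylsilyl)oxy]octa-2,7-dienoate | C=C[C@](C)(CCOCc1ccc(OC)cc1)[C@@H]([C@@H](O[Si](CC)(CC)CC)/C=C(/CBr)C(=O)OCC=C)C(=C)CO[Si](C)(C)C(C)(C)C | intermediate
24 | prop-2-en-1-yl (2E,4S,5R,6S)-2-(bromomethyl)-5-{3-[(tert-butyldimethylsilyl)oxy]prop-1-en-2-yl}-6-(2-hydroxyethyl)-6-methyl-4-[(triethylsilyl)oxy]octa-2,7-dienoate | C=C[C@](C)(CCO)[C@@H]([C@@H](O[Si](CC)(CC)CC)/C=C(/CBr)C(=O)OCC=C)C(=C)CO[Si](C)(C)C(C)(C)C | intermediate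
25 | prop-2-en-1-yl (2E,4S,5R,6S)-2-(bromomethyl)-5-{3-[(tert-butyldimethylsilyl)oxy]prop-1-en-2-yl}-6-methyl-6-(2-oxoethyl)-4-[(triethylsilyl)oxy]octa-2,7-dienoate | C=C[C@](C)(CC=O)[C@@H]([C@@H](O[Si](CC)(CC)CC)/C=C(/CBr)C(=O)OCC=C)C(=C)CO[Si](C)(C)C(C)(C)C | intermediate
26 | (2E,4S,5R,6S)-allylchromium dichloride from 25 (CH2CrCl2 in place of CH2Br) | C=C[C@](C)(CC=O)[C@@H]([C@@H](O[Si](CC)(CC)CC)/C=C(/C[Cr](Cl)Cl)C(=O)OCC=C)C(=C)CO[Si](C)(C)C(C)(C)C | intermediate
27 | prop-2-en-1-yl 2-[(1R,2R,3R,4S,6S)-3-{3-[(tert-butyldimethylsilyl)oxy]prop-1-en-2-yl}-4-ethenyl-6-hydroxy-4-methyl-2-[(triethylsilyl)oxy]cyclohexyl]prop-2-enoate | C=C[C@]1(C)C[C@H](O)[C@@H](C(=C)C(=O)OCC=C)[C@H](O[Si](CC)(CC)CC)[C@H]1C(=C)CO[Si](C)(C)C(C)(C)C | intermediate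
28 | ethyl 2-(hydroxymethyl)prop-2-enoate | CCOC(=O)C(=C)CO | starting material
29 | ethyl 2-{[(tert-butyldimethylsilyl)oxy]methyl}prop-2-enoate | CCOC(=O)C(=C)CO[Si](C)(C)C(C)(C)C | intermediate
30 | 2-{[(tert-butyldimethylsilyl)oxy]methyl}prop-2-enoic acid | OC(=O)C(=C)CO[Si](C)(C)C(C)(C)C | intermediate
31 | prop-2-en-1-yl 2-[(1R,2R,3R,4S,6S)-6-{[2-({[tert-butyldimethylsilyl]oxy}methyl)prop-2-enoyl]oxy}-3-{3-[(tert-butyldimethylsilyl)oxy]prop-1-en-2-yl}-4-ethenyl-4-methyl-2-[(triethylsilyl)oxy]cyclohexyl]prop-2-enoate | C=C[C@]1(C)C[C@H](OC(=O)C(=C)CO[Si](C)(C)C(C)(C)C)[C@@H](C(=C)C(=O)OCC=C)[C@H](O[Si](CC)(CC)CC)[C@H]1C(=C)CO[Si](C)(C)C(C)(C)C | intermediate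
32 | prop-2-en-1-yl 2-[(1S,2R,3R,4S,6S)-4-ethenyl-2-hydroxy-6-{[2-(hydroxymethyl)prop-2-enoyl]oxy}-3-(3-hydroxyprop-1-en-2-yl)-4-methylcyclohexyl]prop-2-enoate | C=C[C@]1(C)C[C@H](OC(=O)C(=C)CO)[C@@H](C(=C)C(=O)OCC=C)[C@H](O)[C@H]1C(=C)CO | intermediate
33 | 2-[(1S,2R,3R,4S,6S)-4-ethenyl-2-hydroxy-6-{[2-(hydroxymethyl)prop-2-enoyl]oxy}-3-(3-hydroxyprop-1-en-2-yl)-4-methylcyclohexyl]prop-2-enoic acid | C=C[C@]1(C)C[C@H](OC(=O)C(=C)CO)[C@@H](C(=C)C(=O)O)[C@H](O)[C@H]1C(=C)CO | target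

## Step count and risk

Total step count: 21. Longest linear sequence: 16 steps (3, 4, 5, 6, 7, 8, 9, 11, 12, 13, 14, 15, 16, 19, 20, 21).

The three steps most likely to fail:

Step 16 (ring closure). The chromium reaction could give the C8 epimer, the 8,12-lactone or simple reduction. The fallback closes the ring by a radical instead of an allylmetal. It sets out from 22: acetylation (Ac2O, pyridine) gives the allylic acetate F5, buffered 2,3-dichloro-5,6-dicyano-1,4-benzoquinone removes the 4-methoxybenzyl group to give the primary alcohol F6, and Dess–Martin oxidation gives the aldehyde acetate F7. SmI2 (THF, tBuOH, −78 °C) then forms the C8 ketyl, which adds 6-exo to C7 of the enoate through the same all-equatorial chair; the resulting enolate of trivalent samarium expels acetate to form the exocyclic methylene, and the route is rejoined at 27.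

Step 12 (hydroalumination/hydroxymethylation). Trapping of the alumino enoate by formaldehyde could be poor, or the geometry could leak. The fallback replaces the aldol-type trapping by a cross-coupling. It sets out from 20: molybdenum-catalysed syn-hydrostannation (Bu3SnH, Mo(CO)3(CNtBu)3 5 mol %, THF, 55 °C) puts tin on C11 and gives the stannyl enoate F3 with C6 cis to the ester. Iododestannylation (I2, CH2Cl2, 0 °C) gives the iodo enoate F4 with retention, and Stille coupling with (tributylstannyl)methanol (PdCl2(MeCN)2 5 mol %, DMF, rt, a ligand-free divalent palladium precatalyst that inserts into the vinyl iodide faster than it ionises the allyl ester) comes back to the route at 22.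

Step 11 (C6 carbinol). The Felkin–Anh ratio from a lithium acetylide may be modest. The fallback sets C6 by reagent control. It sets out from 15: the acetylide 18 is added as before but quenched with aq. NH4Cl, giving the propargylic alcohol F1 as a C6 epimer mixture, and Dess–Martin oxidation converges both epimers on the ynone F2. Reduction with catecholborane and (R)-1-methyl-3,3-diphenyltetrahydro-1H,3H-pyrrolo[1,2-c][1,3,2]oxazaborole (20 mol %, toluene, −78 °C; the alkyne acts as the small group) returns the propargylic alcohol F1 as the (4R) epimer, and Et3SiOTf/2,6-lutidine brings it back to the route at 20.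

Further compounds
F1 | step 11 | prop-2-en-1-yl (4R,5R,6S)-5-{3-[(tert-butyldimethylsilyl)oxy]prop-1-en-2-yl}-4-hydroxy-6-{2-[(4-methoxybenzyl)oxy]ethyl}-6-methyloct-7-en-2-ynoate | C=C[C@](C)(CCOCc1ccc(OC)cc1)[C@@H]([C@@H](O)C#CC(=O)OCC=C)C(=C)CO[Si](C)(C)C(C)(C)C
F2 | step 11 | prop-2-en-1-yl (5R,6S)-5-{3-[(tert-butyldimethylsilyl)oxy]prop-1-en-2-yl}-6-{2-[(4-methoxybenzyl)oxy]ethyl}-6-methyl-4-oxooct-7-en-2-ynoate | C=C[C@](C)(CCOCc1ccc(OC)cc1)[C@@H](C(=O)C#CC(=O)OCC=C)C(=C)CO[Si](C)(C)C(C)(C)C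
F3 | step 12 | prop-2-en-1-yl (2E,4R,5R,6S)-5-{3-[(tert-butyldimethylsilyl)oxy]prop-1-en-2-yl}-6-{2-[(4-methoxybenzyl)oxy]ethyl}-6-methyl-2-(tributylstannyl)-4-[(triethylsilyl)oxy]octa-2,7-dienoate | C=C[C@](C)(CCOCc1ccc(OC)cc1)[C@@H]([C@@H](O[Si](CC)(CC)CC)/C=C(/[Sn](CCCC)(CCCC)CCCC)C(=O)OCC=C)C(=C)CO[Si](C)(C)C(C)(C)C
F4 | step 12 | prop-2-en-1-yl (2E,4R,5R,6S)-5-{3-[(tert-butyldimethylsilyl)oxy]prop-1-en-2-yl}-2-iodo-6-{2-[(4-methoxybenzyl)oxy]ethyl}-6-methyl-4-[(triethylsilyl)oxy]octa-2,7-dienoate | C=C[C@](C)(CCOCc1ccc(OC)cc1)[C@@H]([C@@H](O[Si](CC)(CC)CC)/C=C(/I)C(=O)OCC=C)C(=C)CO[Si](C)(C)C(C)(C)C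
F5 | step 16 | prop-2-en-1-yl (2Z,4S,5R,6S)-2-(acetoxymethyl)-5-{3-[(tert-butyldimethylsilyl)oxy]prop-1-en-2-yl}-6-{2-[(4-methoxybenzyl)oxy]ethyl}-6-methyl-4-[(triethylsilyl)oxy]octa-2,7-dienoate | C=C[C@](C)(CCOCc1ccc(OC)cc1)[C@@H]([C@@H](O[Si](CC)(CC)CC)/C=C(/COC(C)=O)C(=O)OCC=C)C(=C)CO[Si](C)(C)C(C)(C)C
F6 | step 16 | prop-2-en-1-yl (2Z,4S,5R,6S)-2-(acetoxymethyl)-5-{3-[(tert-butyldimethylsilyl)oxy]prop-1-en-2-yl}-6-(2-hydroxyethyl)-6-methyl-4-[(triethylsilyl)oxy]octa-2,7-dienoate | C=C[C@](C)(CCO)[C@@H]([C@@H](O[Si](CC)(CC)CC)/C=C(/COC(C)=O)C(=O)OCC=C)C(=C)CO[Si](C)(C)C(C)(C)C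
F7 | step 16 | prop-2-en-1-yl (2Z,4S,5R,6S)-2-(acetoxymethyl)-5-{3-[(tert-butyldimethylsilyl)oxy]prop-1-en-2-yl}-6-methyl-6-(2-oxoethyl)-4-[(triethylsilyl)oxy]octa-2,7-dienoate | C=C[C@](C)(CC=O)[C@@H]([C@@H](O[Si](CC)(CC)CC)/C=C(/COC(C)=O)C(=O)OCC=C)C(=C)CO[Si](C)(C)C(C)(C)C
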